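Ring B is numbered from the bridge carbon B1 round to B4 (hydroxyl), B5 (isobutyryl) and B6 (hydroxyl). The route rests on cutting the B5–C(acyl) and B6–O bonds together: because the acyl carbon B5 and the hydroxyl carbon B6 are neighbours, enclosed by oxygenated B4 and bridge carbon B1, a B5–B6 aryne can take up isobutyric acid across its triple bond in one operation. The aryne precursor is the benzyl-protected diarylmethane carrying trimethylsilyl at B5 and triflate at B6, assembled from two separately functionalised rings. Acetylation of the single open carbon of ring A and hydrogenolysis finish the synthesis.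

Key step: step 11

Remark: 3,5-bis(benzyloxy)phenol and 1-iodo-3-methylbutane are taken as commercial building blocks, so the isopentyl group enters by alkylation of an aryllithium and no alkene has to be hydrogenated beside benzyl ethers.
Remark: the target has no stereocenter, so no configuration has to be set or preserved.

Step 1
Reactants: 1 2-methylphloroglucinol
Product: 3 2,4,6-trihydroxy-3-methylbenzaldehyde, via aryl iminium chloride 2 (not isolated)
Conditions: POCl3, DMF, EtOAc, 0 °C → rt; then H2O, 60 °C
Reagents that add atoms: N,N-dimethylformamide CN(C)C=O; water O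
Why: Vilsmeier–Haack formylation of the very electron-rich ring at one of its two symmetry-equivalent open carbons, the iminium group preventing a second attack until it is hydrolysed.

Step 2
Reactants: 3 2,4,6-trihydroxy-3-methylbenzaldehyde
Product: 4 4,6-bis(benzyloxy)-2-hydroxy-3-methylbenzaldehyde
Conditions: BnBr (2.05 equiv), K2CO3 (2.2 equiv), DMF, 0 °C → rt
Reagents that add atoms: benzyl bromide BrCc1ccccc1
Why: Williamson etherification that should follow acidity and access, the para hydroxyl reacting first and then the ortho hydroxyl with a hydrogen neighbour, while the hydroxyl wedged between methyl and formyl stays hydrogen-bonded to the carbonyl (any regioisomer is removed by chromatography).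

Step 3
Reactants: 4 4,6-bis(benzyloxy)-2-hydroxy-3-methylbenzaldehyde
Product: 5 4,6-bis(benzyloxy)-2-methoxy-3-methylbenzaldehyde
Conditions: MeI (3 equiv), K2CO3, DMF, 45 °C
Reagents that add atoms: iodomethane CI
Why: Williamson methylation in which the small electrophile and the polar aprotic solvent should overcome the chelated, hindered phenol.

Step 4
Reactants: 5 4,6-bis(benzyloxy)-2-methoxy-3-methylbenzaldehyde
Product: 6 [4,6-bis(benzyloxy)-2-methoxy-3-methylphenyl]methanol
Conditions: NaBH4, THF/MeOH, 0 °C; neutral work-up, used crude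
Reagents that add atoms: none
Why: Hydride reduction of the aldehyde to the benzylic alcohol, which is kept away from acid because it ionises easily.

Step 5
Reactants: 7 3,5-bis(benzyloxy)phenol
Product: 8 [3,5-bis(benzyloxy)phenoxy]triisopropylsilane
Conditions: TIPSCl, imidazole, DMF, rt
Reagents that add atoms: chlorotriisopropylsilane CC(C)[Si](Cl)(C(C)C)C(C)C
Why: Standard O-silylation, giving a bulky silyl ether that survives n-BuLi and directs lithiation poorly.

Step 6
Reactants: 8 [3,5-bis(benzyloxy)phenoxy]triisopropylsilane; 9 1-iodo-3-methylbutane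
Product: 11 [3,5-bis(benzyloxy)-4-(3-methylbutyl)phenoxy]triisopropylsilane, via aryllithium 10 (not isolated)
Conditions: n-BuLi (1.2 equiv), THF, 0 °C, 1.5 h; then 9 (1.5 equiv), 0 °C → rt
Reagents that add atoms: none
Why: Directed ortho-metalation at the carbon between the two benzyloxy groups, the kinetically favoured site because both ether oxygens coordinate lithium and the silyloxy group shields its neighbours, followed by SN2 alkylation of the aryllithium by the primary iodide.

Step 7
Reactants: 11 [3,5-bis(benzyloxy)-4-(3-methylbutyl)phenoxy]triisopropylsilane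
Product: 12 3,5-bis(benzyloxy)-4-(3-methylbutyl)phenol
Conditions: TBAF (1.1 equiv), AcOH (1.1 equiv), THF, 0 °C
Reagents that add atoms: none
Why: Fluoride-induced cleavage of the aryl silyl ether, buffered so that the electron-rich phenoxide is not exposed to air as a free anion.

Step 8
Reactants: 12 3,5-bis(benzyloxy)-4-(3-methylbutyl)phenol
Product: 13 3,5-bis(benzyloxy)-2-bromo-4-(3-methylbutyl)phenol
Conditions: NBS (1.0 equiv), CH2Cl2, −78 → −20 °C
Reagents that add atoms: N-bromosuccinimide O=C1CCC(=O)N1Br
Why: Electrophilic aromatic bromination of a symmetric phenol whose para position is blocked and whose two ortho carbons are equivalent, carried out before the rings are joined so that no carbon of ring A meets the brominating agent.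

Step 9
Reactants: 13 3,5-bis(benzyloxy)-2-bromo-4-(3-methylbutyl)phenol; 6 [4,6-bis(benzyloxy)-2-methoxy-3-methylphenyl]methanol
Product: 14 3,5-bis(benzyloxy)-2-{[4,6-bis(benzyloxy)-2-methoxy-3-methylphenyl]methyl}-6-bromo-4-(3-methylbutyl)phenol
Conditions: 13 (1.5 equiv), TsOH·H2O (10 mol %), CH2Cl2, 0 °C, slow addition of 6
Reagents that add atoms: none
Why: Friedel–Crafts benzylation in which the acid ionises 6 to a trioxygenated benzylic cation that is captured by the only unsubstituted carbon of 13 (future B1), so a second alkylation of ring B is impossible, while excess 13 and slow addition keep the cation from ring A of another molecule.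

Step 10
Reactants: 14 3,5-bis(benzyloxy)-2-{[4,6-bis(benzyloxy)-2-methoxy-3-methylphenyl]methyl}-6-bromo-4-(3-methylbutyl)phenol
Product: 17 3,5-bis(benzyloxy)-2-{[4,6-bis(benzyloxy)-2-methoxy-3-methylphenyl]methyl}-4-(3-methylbutyl)-6-(trimethylsilyl)phenyl trifluoromethanesulfonate, via O-trimethylsilyl ether 15 (not isolated), via lithium silylphenoxide 16 (not isolated)
Conditions: HMDS, THF, 70 °C, then volatiles removed; n-BuLi (1.05 equiv), THF, −100 → −78 °C; Tf2O (1.2 equiv), −100 °C → rt
Reagents that add atoms: hexamethyldisilazane C[Si](C)(C)N[Si](C)(C)C; triflic anhydride O=S(=O)(OS(=O)(=O)C(F)(F)F)C(F)(F)F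
Why: O-silylation followed by bromine–lithium exchange, which at this temperature outruns lithiation between the benzyloxy groups of ring A, sets off the 1,3 oxygen-to-carbon silyl shift (retro-Brook rearrangement), and the phenoxide released is O-triflated, the standard entry to ortho-silylaryl triflates.

Step 11
Reactants: 17 3,5-bis(benzyloxy)-2-{[4,6-bis(benzyloxy)-2-methoxy-3-methylphenyl]methyl}-4-(3-methylbutyl)-6-(trimethylsilyl)phenyl trifluoromethanesulfonate; 18 isobutyric acid
Product: 20 1-{2,4-bis(benzyloxy)-5-{[4,6-bis(benzyloxy)-2-methoxy-3-methylphenyl]methyl}-6-hydroxy-3-(3-methylbutyl)phenyl}-2-methylpropan-1-one, via aryne 19 (not isolated)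
Conditions: i-PrCO2H (1.5 equiv), CsF (5 equiv), THF (0.05 M), sealed tube, 125 °C
Reagents that add atoms: none
Why: Fluoride attacks silicon at B5 and triflate leaves from B6, giving the B5–B6 aryne 19; cesium isobutyrate then adds through oxygen to B6, and the aryl anion generated at B5 attacks the ester carbonyl in a four-membered transition state whose collapse moves the acyl group from oxygen to carbon and leaves the B6 phenoxide. The closest known reaction is the fluoride-induced insertion of arynes into the C–O bond of carboxylic acids, which gives ortho-hydroxyaryl ketones and shows the same orientation with 3-alkoxyarynes. No ring is closed, the four-membered species being only transient, and no stereocenter is created. The selectivity needed is regiochemical: the benzyloxy group at B4 withdraws inductively, so the nucleophile should add at the remote carbon B6 and the charge should develop at B5 next to the C–O bond, an electronic bias that should outweigh the steric influence of the benzylic substituent at B1. Because the acyl group migrates within the adduct it can reach B5 despite its two ortho neighbours, and high temperature, dilution and the neutralisation of the acid by CsF should favour this shift over protonation of the aryl anion.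

Step 12
Reactants: 20 1-{2,4-bis(benzyloxy)-5-{[4,6-bis(benzyloxy)-2-methoxy-3-methylphenyl]methyl}-6-hydroxy-3-(3-methylbutyl)phenyl}-2-methylpropan-1-one
Product: 21 1-{3-{[3-acetyl-2,4-bis(benzyloxy)-6-methoxy-5-methylphenyl]methyl}-4,6-bis(benzyloxy)-2-hydroxy-5-(3-methylbutyl)phenyl}-2-methylpropan-1-one
Conditions: AcOH (5 equiv), TFAA (5 equiv), CH2Cl2, 0 °C → rt; then K2CO3, MeOH, rt (work-up)
Reagents that add atoms: acetic acid CC(=O)O
Why: Friedel–Crafts acylation by acetyl trifluoroacetate formed in situ at the single unsubstituted carbon of ring A, which is activated by two ortho benzyloxy groups and the para methoxy group, with no metal halide present to strip benzyl ethers and a mild basic work-up to free the B6 phenol if it is esterified.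

Step 13
Reactants: 21 1-{3-{[3-acetyl-2,4-bis(benzyloxy)-6-methoxy-5-methylphenyl]methyl}-4,6-bis(benzyloxy)-2-hydroxy-5-(3-methylbutyl)phenyl}-2-methylpropan-1-one
Product: 22 1-{3-[(3-acetyl-2,4-dihydroxy-6-methoxy-5-methylphenyl)methyl]-2,4,6-trihydroxy-5-(3-methylbutyl)phenyl}-2-methylpropan-1-one (target)
Conditions: H2 (1 atm), 10% Pd/C, EtOAc/MeOH, rt
Reagents that add atoms: none
Why: Catalytic hydrogenolysis of the four benzyl ethers, under which the hydrogen-bonded aryl ketones, the methyl ether and the diarylmethane link should remain untouched if the reaction is stopped at full debenzylation.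

Compound list
1 | 2-methylphloroglucinol | Cc1c(O)cc(O)cc1O | starting material
2 | N-[(2,4,6-trihydroxy-3-methylphenyl)methylidene]-N-methylmethanaminium chloride | C[N+](C)=Cc1c(O)cc(O)c(C)c1O.[Cl-] | intermediate
3 | 2,4,6-trihydroxy-3-methylbenzaldehyde | O=Cc1c(O)cc(O)c(C)c1O | intermediate
4 | 4,6-bis(benzyloxy)-2-hydroxy-3-methylbenzaldehyde | O=Cc1c(O)c(C)c(OCc2ccccc2)cc1OCc1ccccc1 | intermediate
5 | 4,6-bis(benzyloxy)-2-methoxy-3-methylbenzaldehyde | COc1c(C)c(OCc2ccccc2)cc(OCc2ccccc2)c1C=O | intermediate
6 | [4,6-bis(benzyloxy)-2-methoxy-3-methylphenyl]methanol | COc1c(C)c(OCc2ccccc2)cc(OCc2ccccc2)c1CO | intermediate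
7 | 3,5-bis(benzyloxy)phenol | Oc1cc(OCc2ccccc2)cc(OCc2ccccc2)c1 | starting material
8 | [3,5-bis(benzyloxy)phenoxy]triisopropylsilane | CC(C)[Si](Oc1cc(OCc2ccccc2)cc(OCc2ccccc2)c1)(C(C)C)C(C)C | intermediate
9 | 1-iodo-3-methylbutane | CC(C)CCI | starting material
10 | [2,6-bis(benzyloxy)-4-(triisopropylsilyloxy)phenyl]lithium | [Li]c1c(OCc2ccccc2)cc(O[Si](C(C)C)(C(C)C)C(C)C)cc1OCc1ccccc1 | intermediate
11 | [3,5-bis(benzyloxy)-4-(3-methylbutyl)phenoxy]triisopropylsilane | CC(C)CCc1c(OCc2ccccc2)cc(O[Si](C(C)C)(C(C)C)C(C)C)cc1OCc1ccccc1 | intermediate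
12 | 3,5-bis(benzyloxy)-4-(3-methylbutyl)phenol | CC(C)CCc1c(OCc2ccccc2)cc(O)cc1OCc1ccccc1 | intermediate
13 | 3,5-bis(benzyloxy)-2-bromo-4-(3-methylbutyl)phenol | CC(C)CCc1c(OCc2ccccc2)cc(O)c(Br)c1OCc1ccccc1 | intermediate
14 | 3,5-bis(benzyloxy)-2-{[4,6-bis(benzyloxy)-2-methoxy-3-methylphenyl]methyl}-6-bromo-4-(3-methylbutyl)phenol | COc1c(C)c(OCc2ccccc2)cc(OCc2ccccc2)c1Cc1c(OCc2ccccc2)c(CCC(C)C)c(OCc2ccccc2)c(Br)c1O | intermediate
15 | O-trimethylsilyl ether of 14 | COc1c(C)c(OCc2ccccc2)cc(OCc2ccccc2)c1Cc1c(OCc2ccccc2)c(CCC(C)C)c(OCc2ccccc2)c(Br)c1O[Si](C)(C)C | intermediate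
16 | lithium 3,5-bis(benzyloxy)-2-{[4,6-bis(benzyloxy)-2-methoxy-3-methylphenyl]methyl}-4-(3-methylbutyl)-6-(trimethylsilyl)phenoxide | COc1c(C)c(OCc2ccccc2)cc(OCc2ccccc2)c1Cc1c(OCc2ccccc2)c(CCC(C)C)c(OCc2ccccc2)c([Si](C)(C)C)c1[O-].[Li+] | intermediate
17 | 3,5-bis(benzyloxy)-2-{[4,6-bis(benzyloxy)-2-methoxy-3-methylphenyl]methyl}-4-(3-methylbutyl)-6-(trimethylsilyl)phenyl trifluoromethanesulfonate | COc1c(C)c(OCc2ccccc2)cc(OCc2ccccc2)c1Cc1c(OCc2ccccc2)c(CCC(C)C)c(OCc2ccccc2)c([Si](C)(C)C)c1OS(=O)(=O)C(F)(F)F | intermediate
18 | isobutyric acid | CC(C)C(=O)O | starting material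
19 | B5–B6 aryne of the protected diarylmethane | COc1c(C)c(OCc2ccccc2)cc(OCc2ccccc2)c1CC1=C(OCc2ccccc2)C(CCC(C)C)=C(OCc2ccccc2)C#C1 | intermediate
20 | 1-{2,4-bis(benzyloxy)-5-{[4,6-bis(benzyloxy)-2-methoxy-3-methylphenyl]methyl}-6-hydroxy-3-(3-methylbutyl)phenyl}-2-methylpropan-1-one | COc1c(C)c(OCc2ccccc2)cc(OCc2ccccc2)c1Cc1c(OCc2ccccc2)c(CCC(C)C)c(OCc2ccccc2)c(C(=O)C(C)C)c1O | intermediate
21 | 1-{3-{[3-acetyl-2,4-bis(benzyloxy)-6-methoxy-5-methylphenyl]methyl}-4,6-bis(benzyloxy)-2-hydroxy-5-(3-methylbutyl)phenyl}-2-methylpropan-1-one | COc1c(C)c(OCc2ccccc2)c(C(C)=O)c(OCc2ccccc2)c1Cc1c(OCc2ccccc2)c(CCC(C)C)c(OCc2ccccc2)c(C(=O)C(C)C)c1O | intermediate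
22 | 1-{3-[(3-acetyl-2,4-dihydroxy-6-methoxy-5-methylphenyl)methyl]-2,4,6-trihydroxy-5-(3-methylbutyl)phenyl}-2-methylpropan-1-one | COc1c(C)c(O)c(C(C)=O)c(O)c1Cc1c(O)c(CCC(C)C)c(O)c(C(=O)C(C)C)c1O | target

Total step count: 13. Longest linear sequence: 9 steps (steps 1–4 or 5–8, followed by steps 9–13).

Steps most likely to fail

Step 11. The aryl anion at B5 may be protonated before it reaches the ester carbonyl, which would stop the sequence at O-arylation. An ether oxygen of ring A ortho to the bridge may capture B6 of the aryne through a six-membered transition state. The carboxylate may also add with the opposite orientation. The fallback sets out from bromophenol 14 and avoids the aryne altogether. The B6 hydroxyl is esterified with isobutyryl chloride (Et3N, DMAP, CH2Cl2) to give the ortho-bromoaryl isobutyrate F1. Treatment of F1 with t-BuLi (2.1 equiv) in THF at −100 °C should bring about bromine–lithium exchange at B5 followed by 1,3 oxygen-to-carbon acyl migration, an anionic Fries-type rearrangement known for ortho-haloaryl esters. Protonation then gives 20, where the route is rejoined.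

Step 9. The benzylic cation from 6 may be consumed by ring A of a second molecule, either at its open carbon or by ipso attack with loss of formaldehyde, faster than by the hindered carbon of 13. Acid may also cause loss or migration of the bromine. The fallback replaces cationic alkylation by carbanion addition and sets out from silyl ether 11 and aldehyde 5. Compound 11 is dibrominated at its two equivalent open carbons with NBS (2.1 equiv) to give the dibromide F2. One bromine is exchanged with n-BuLi (1.0 equiv, THF, −78 °C), and the aryllithium F3 is added to aldehyde 5 to give the racemic diarylmethanol F4. Ionic hydrogenation with Et3SiH and TFA in CH2Cl2 at −20 °C should remove the doubly benzylic hydroxyl and give the silyl-protected diarylmethane F5. TBAF then frees the phenol to give 14, where the route is rejoined.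

Step 12. Electrophilic attack at the open carbon of ring A may be retarded by the two flanking benzyloxy groups, so that acid-induced loss or transfer of benzyl groups, cleavage of the diarylmethane link, or acylation on oxygen overtakes C-acylation. The fallback reverses the order of the last two operations and sets out from 20. Hydrogenolysis (H2, 10% Pd/C, EtOAc/MeOH) first gives the pentaphenol F6, in which that carbon is flanked only by small hydroxyl groups and is still the sole open ring carbon. C-acetylation of F6 with AcOH and BF3·OEt2 at 70 °C, the classical acylation of phloroglucinols driven by boron chelation, followed by hydrolysis of the chelate with aqueous NaOAc in MeOH, should give the target 22.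

Further compounds
F1 | step 11 | 3,5-bis(benzyloxy)-2-{[4,6-bis(benzyloxy)-2-methoxy-3-methylphenyl]methyl}-6-bromo-4-(3-methylbutyl)phenyl 2-methylpropanoate | COc1c(C)c(OCc2ccccc2)cc(OCc2ccccc2)c1Cc1c(OCc2ccccc2)c(CCC(C)C)c(OCc2ccccc2)c(Br)c1OC(=O)C(C)C
F2 | step 9 | [3,5-bis(benzyloxy)-2,6-dibromo-4-(3-methylbutyl)phenoxy]triisopropylsilane | CC(C)CCc1c(OCc2ccccc2)c(Br)c(O[Si](C(C)C)(C(C)C)C(C)C)c(Br)c1OCc1ccccc1
F3 | step 9 | [2,4-bis(benzyloxy)-5-bromo-3-(3-methylbutyl)-6-(triisopropylsilyloxy)phenyl]lithium | [Li]c1c(OCc2ccccc2)c(CCC(C)C)c(OCc2ccccc2)c(Br)c1O[Si](C(C)C)(C(C)C)C(C)C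
F4 | step 9 | racemic [4,6-bis(benzyloxy)-2-methoxy-3-methylphenyl][2,4-bis(benzyloxy)-5-bromo-3-(3-methylbutyl)-6-(triisopropylsilyloxy)phenyl]methanol | COc1c(C)c(OCc2ccccc2)cc(OCc2ccccc2)c1C(O)c1c(OCc2ccccc2)c(CCC(C)C)c(OCc2ccccc2)c(Br)c1O[Si](C(C)C)(C(C)C)C(C)C
F5 | step 9 | {3,5-bis(benzyloxy)-2-{[4,6-bis(benzyloxy)-2-methoxy-3-methylphenyl]methyl}-6-bromo-4-(3-methylbutyl)phenoxy}triisopropylsilane | COc1c(C)c(OCc2ccccc2)cc(OCc2ccccc2)c1Cc1c(OCc2ccccc2)c(CCC(C)C)c(OCc2ccccc2)c(Br)c1O[Si](C(C)C)(C(C)C)C(C)C
F6 | step 12 | 1-{3-[(2,4-dihydroxy-6-methoxy-5-methylphenyl)methyl]-2,4,6-trihydroxy-5-(3-methylbutyl)phenyl}-2-methylpropan-1-one | COc1c(C)c(O)cc(O)c1Cc1c(O)c(CCC(C)C)c(O)c(C(=O)C(C)C)c1O
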